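**Plan**
- Cuts, in retrosynthetic order: the two O–benzyl bonds and the three benzylic CH2 groups (back to C=O). Then, in each outer phenol ring (C1' on the carbonyl, C4' bearing OH), the ring bonds C1'–C6' and C2'–C3', which leaves three propynoyl groups. Then the three C(O)–C≡C bonds, the aryl–CH2 bond of the arylethyl arm, and last the central ring.
- Enabling feature: take the central ring as C1 (OMe), C2, C3 (OH), C4, C5 (CH2CH2Ar), C6. The rings hung by one carbon from C2, C4 and C6 are the same 4-hydroxyphenyl unit with its oxygen para to the link, which is the pattern a 1-alkoxy-3-silyloxybutadiene gives with a terminal alkynyl ketone.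
- Forward: central ring from three molecules of diethyl malonate; its three phenols told apart as OMe, OBn and OTf; arylethyl arm by B-alkyl Suzuki coupling; esters to aldehydes to terminal ynones; the three outer rings close together in one threefold Diels–Alder/aromatization; ketones to CH2; benzyl ethers off.
- Stereochemistry: the target has no stereocentre; the carbinol centres of 13 and the CH(OMe) centres of 16 are transient and erased in the next operation.

Key step: step 11

Remark: 13 and 16 are handled as mixtures of diastereomers and are therefore drawn without configuration. Steps 1, 9 and 11 each consume three molecules of one building block per molecule of product; the second and third molecules are entered under "Reagents that add atoms".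

**Step 1**
Reactants: 1 diethyl malonate (3 equiv; three molecules combine)
Product: 2 triethyl 2,4,6-trihydroxybenzene-1,3,5-tricarboxylate
Conditions: NaOEt (1 equiv per malonate), neat, 140–150 °C, EtOH distilled off; then aq. HCl
Reagents that add atoms: diethyl malonate (second molecule), CCOC(=O)CC(=O)OCC; diethyl malonate (third molecule), CCOC(=O)CC(=O)OCC
Why: Classical Claisen/Dieckmann self-condensation of sodiomalonate, in which three malonate units are joined by three C-acylations with loss of three ethanol and the cyclic triketo triester enolizes to the aromatic phloroglucinol.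

**Step 2**
Reactants: 2 triethyl 2,4,6-trihydroxybenzene-1,3,5-tricarboxylate
Product: 3 triethyl 2,4-dihydroxy-6-methoxybenzene-1,3,5-tricarboxylate
Conditions: MeI (0.9 equiv), K2CO3 (1 equiv), DMF, 40 °C
Reagents that add atoms: iodomethane, CI
Why: Williamson O-methylation of an acidic salicylate-type phenol; the three hydroxyls are equivalent, so the halide is kept limiting, the mono-ether should be the main component of a separable mixture, and unreacted 2 is recycled.

**Step 3**
Reactants: 3 triethyl 2,4-dihydroxy-6-methoxybenzene-1,3,5-tricarboxylate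
Product: 4 triethyl 2-(benzyloxy)-4-hydroxy-6-methoxybenzene-1,3,5-tricarboxylate
Conditions: BnBr (0.95 equiv), K2CO3 (1 equiv), DMF, 50 °C
Reagents that add atoms: benzyl bromide, BrCc1ccccc1
Why: Second Williamson etherification on one of the two equivalent hydroxyls of 3, again with limiting halide and recycling of recovered 3; the fully substituted ring excludes C-alkylation.

**Step 4**
Reactants: 4 triethyl 2-(benzyloxy)-4-hydroxy-6-methoxybenzene-1,3,5-tricarboxylate
Product: 5 triethyl 2-(benzyloxy)-4-methoxy-6-{[(trifluoromethyl)sulfonyl]oxy}benzene-1,3,5-tricarboxylate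
Conditions: Tf2O, pyridine, CH2Cl2, 0 °C to rt
Reagents that add atoms: trifluoromethanesulfonic anhydride, O=S(=O)(OS(=O)(=O)C(F)(F)F)C(F)(F)F
Why: O-sulfonylation of the last, now unique phenol gives an electron-poor aryl triflate that is well set up for oxidative addition.

**Step 5**
Reactants: 6 3-(benzyloxy)benzaldehyde
Product: 7 1-(benzyloxy)-3-ethenylbenzene
Conditions: Ph3PCH3Br, KOtBu, THF, 0 °C to rt
Reagents that add atoms: methyltriphenylphosphonium bromide, C[P+](c1ccccc1)(c1ccccc1)c1ccccc1.[Br-]
Why: Wittig methylenation of a non-enolizable aryl aldehyde, with the benzyl ether inert to the ylide.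

**Step 6**
Reactants: 7 1-(benzyloxy)-3-ethenylbenzene; 5 triethyl 2-(benzyloxy)-4-methoxy-6-{[(trifluoromethyl)sulfonyl]oxy}benzene-1,3,5-tricarboxylate
Product: 9 triethyl 2-(benzyloxy)-4-methoxy-6-{2-[3-(benzyloxy)phenyl]ethyl}benzene-1,3,5-tricarboxylate, via B-alkyl-9-BBN adduct 8 (not isolated)
Conditions: 9-BBN, THF, rt; then 5, PdCl2(dppf) (dppf = 1,1'-bis(diphenylphosphino)ferrocene, 5 mol %), K3PO4, THF–DMF–H2O, 60 °C
Reagents that add atoms: none
Why: Anti-Markovnikov hydroboration of the styrene followed by B-alkyl Suzuki–Miyaura coupling, in which zerovalent palladium inserts readily into the ester-flanked triflate and the wide-bite-angle diphosphine favours reductive elimination over β-hydride elimination, while esters and benzyl ethers are tolerated.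

**Step 7**
Reactants: 9 triethyl 2-(benzyloxy)-4-methoxy-6-{2-[3-(benzyloxy)phenyl]ethyl}benzene-1,3,5-tricarboxylate
Product: 10 [2-(benzyloxy)-4-methoxy-6-{2-[3-(benzyloxy)phenyl]ethyl}benzene-1,3,5-triyl]trimethanol
Conditions: LiAlH4, THF, 0 °C to reflux; Fieser work-up
Reagents that add atoms: none
Why: Hydride reduction of the three aryl esters to benzylic alcohols, with reflux to overcome the two ortho substituents at each ester and with the methyl and benzyl ethers inert.

**Step 8**
Reactants: 10 [2-(benzyloxy)-4-methoxy-6-{2-[3-(benzyloxy)phenyl]ethyl}benzene-1,3,5-triyl]trimethanol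
Product: 11 2-(benzyloxy)-4-methoxy-6-{2-[3-(benzyloxy)phenyl]ethyl}benzene-1,3,5-tricarbaldehyde
Conditions: Dess–Martin periodinane, CH2Cl2, rt
Reagents that add atoms: none
Why: Dess–Martin oxidation of primary benzylic alcohols stops cleanly at the non-enolizable aldehydes under near-neutral conditions.

**Step 9**
Reactants: 11 2-(benzyloxy)-4-methoxy-6-{2-[3-(benzyloxy)phenyl]ethyl}benzene-1,3,5-tricarbaldehyde; 12 ethynylmagnesium bromide (3 equiv react, one per aldehyde; 4.5 equiv used)
Product: 13 1,1',1''-[2-(benzyloxy)-4-methoxy-6-{2-[3-(benzyloxy)phenyl]ethyl}benzene-1,3,5-triyl]tris(prop-2-yn-1-ol) (mixture of diastereomers)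
Conditions: THF, −20 to 0 °C; aqueous NH4Cl work-up
Reagents that add atoms: ethynylmagnesium bromide (second molecule), C#C[Mg]Br; ethynylmagnesium bromide (third molecule), C#C[Mg]Br
Why: Grignard 1,2-addition of the small ethynyl nucleophile to each of the three crowded but non-enolizable aryl aldehydes; the three carbinol centres form without control, which is immaterial because they are oxidized in the next step.

**Step 10**
Reactants: 13 1,1',1''-[2-(benzyloxy)-4-methoxy-6-{2-[3-(benzyloxy)phenyl]ethyl}benzene-1,3,5-triyl]tris(prop-2-yn-1-ol)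
Product: 14 1,1',1''-[2-(benzyloxy)-4-methoxy-6-{2-[3-(benzyloxy)phenyl]ethyl}benzene-1,3,5-triyl]tris(prop-2-yn-1-one)
Conditions: Dess–Martin periodinane, CH2Cl2, 0 °C to rt; used without storage
Reagents that add atoms: none
Why: Dess–Martin oxidation of secondary propargylic benzylic alcohols to ynones under non-nucleophilic conditions that the Michael-acceptor alkynones should tolerate.

**Step 11**
Reactants: 14 1,1',1''-[2-(benzyloxy)-4-methoxy-6-{2-[3-(benzyloxy)phenyl]ethyl}benzene-1,3,5-triyl]tris(prop-2-yn-1-one); 15 trans-1-methoxy-3-(trimethylsilyloxy)buta-1,3-diene (3 equiv react, one per ynone; about 6 equiv used)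
Product: 17 [2-(benzyloxy)-4-methoxy-6-{2-[3-(benzyloxy)phenyl]ethyl}benzene-1,3,5-triyl]tris[(4-hydroxyphenyl)methanone], via threefold cycloadduct 16 (not isolated)
Conditions: toluene, rt to 80 °C; then 1 M HCl, THF, rt
Reagents that add atoms: trans-1-methoxy-3-(trimethylsilyloxy)buta-1,3-diene (second molecule), CO/C=C/C(=C)O[Si](C)(C)C; trans-1-methoxy-3-(trimethylsilyloxy)buta-1,3-diene (third molecule), CO/C=C/C(=C)O[Si](C)(C)C
Why: Each terminal ynone is an activated dienophile that adds one molecule of the electron-rich diene in a normal-electron-demand, asynchronous [4+2] cycloaddition, the closest known reaction type being the benzannulation of acetylenic ketones and esters with this diene to para-hydroxyaryl carbonyl compounds. Each of the three six-membered rings closes intermolecularly in this [4+2] mode, the diene CH2 terminus joining the terminal alkyne carbon and the CH(OMe) terminus joining the carbonyl-bearing alkyne carbon, to give the 1,4-cyclohexadienes of 16. Aqueous acid then hydrolyses the silyl enol ethers and expels methanol, and tautomerization of the dienones delivers three phenols, so that the CH(OMe) centres of 16 are destroyed and no stereocentre remains. The selectivity needed is regiochemical (hydroxyl para and not meta to the carbonyl) and is secured by pairing the nucleophilic C4 of the diene with the electrophilic β-carbon of the ynone. The reacting alkyne carbons lie two and three atoms away from the hexasubstituted ring, so crowding at the core should not slow the cycloaddition, and the ortho oxygens are capped as methyl and benzyl ethers so that no chromone can form by oxa-Michael closure.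

**Step 12**
Reactants: 17 [2-(benzyloxy)-4-methoxy-6-{2-[3-(benzyloxy)phenyl]ethyl}benzene-1,3,5-triyl]tris[(4-hydroxyphenyl)methanone]
Product: 18 4,4',4''-{[2-(benzyloxy)-4-methoxy-6-{2-[3-(benzyloxy)phenyl]ethyl}benzene-1,3,5-triyl]tris(methylene)}triphenol
Conditions: Et3SiH (excess), CF3CO2H, CH2Cl2, 0 °C to rt
Reagents that add atoms: none
Why: Ionic hydrogenation of diaryl ketones, in which protonation, hydride transfer, ionization to a diarylmethyl cation stabilized by the para-hydroxyphenyl ring and a second hydride transfer give CH2; any partial loss of a benzyl ether would converge on the target in step 13.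

**Step 13**
Reactants: 18 4,4',4''-{[2-(benzyloxy)-4-methoxy-6-{2-[3-(benzyloxy)phenyl]ethyl}benzene-1,3,5-triyl]tris(methylene)}triphenol
Product: 19 3-[2-(3-hydroxyphenyl)ethyl]-2,4,6-tris(4-hydroxybenzyl)-5-methoxyphenol
Conditions: H2 (1 atm), Pd/C, EtOAc–MeOH, rt
Reagents that add atoms: none
Why: Catalytic hydrogenolysis of the two aryl benzyl ethers, with the diarylmethane and bibenzyl C–C bonds inert under these conditions.

**Compound list**
1 | diethyl malonate | CCOC(=O)CC(=O)OCC | starting material
2 | triethyl 2,4,6-trihydroxybenzene-1,3,5-tricarboxylate | CCOC(=O)c1c(O)c(C(=O)OCC)c(O)c(C(=O)OCC)c1O | intermediate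
3 | triethyl 2,4-dihydroxy-6-methoxybenzene-1,3,5-tricarboxylate | CCOC(=O)c1c(OC)c(C(=O)OCC)c(O)c(C(=O)OCC)c1O | intermediate
4 | triethyl 2-(benzyloxy)-4-hydroxy-6-methoxybenzene-1,3,5-tricarboxylate | CCOC(=O)c1c(OC)c(C(=O)OCC)c(OCc2ccccc2)c(C(=O)OCC)c1O | intermediate
5 | triethyl 2-(benzyloxy)-4-methoxy-6-{[(trifluoromethyl)sulfonyl]oxy}benzene-1,3,5-tricarboxylate | CCOC(=O)c1c(OC)c(C(=O)OCC)c(OCc2ccccc2)c(C(=O)OCC)c1OS(=O)(=O)C(F)(F)F | intermediate
6 | 3-(benzyloxy)benzaldehyde | O=Cc1cccc(OCc2ccccc2)c1 | starting material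
7 | 1-(benzyloxy)-3-ethenylbenzene | C=Cc1cccc(OCc2ccccc2)c1 | intermediate
8 | 9-{2-[3-(benzyloxy)phenyl]ethyl}-9-borabicyclo[3.3.1]nonane (not isolated) | C(Cc1cccc(OCc2ccccc2)c1)B1C2CCCC1CCC2 | intermediate
9 | triethyl 2-(benzyloxy)-4-methoxy-6-{2-[3-(benzyloxy)phenyl]ethyl}benzene-1,3,5-tricarboxylate | CCOC(=O)c1c(OC)c(C(=O)OCC)c(OCc2ccccc2)c(C(=O)OCC)c1CCc1cccc(OCc2ccccc2)c1 | intermediate
10 | [2-(benzyloxy)-4-methoxy-6-{2-[3-(benzyloxy)phenyl]ethyl}benzene-1,3,5-triyl]trimethanol | OCc1c(OC)c(CO)c(OCc2ccccc2)c(CO)c1CCc1cccc(OCc2ccccc2)c1 | intermediate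
11 | 2-(benzyloxy)-4-methoxy-6-{2-[3-(benzyloxy)phenyl]ethyl}benzene-1,3,5-tricarbaldehyde | O=Cc1c(OC)c(C=O)c(OCc2ccccc2)c(C=O)c1CCc1cccc(OCc2ccccc2)c1 | intermediate
12 | ethynylmagnesium bromide | C#C[Mg]Br | starting material
13 | 1,1',1''-[2-(benzyloxy)-4-methoxy-6-{2-[3-(benzyloxy)phenyl]ethyl}benzene-1,3,5-triyl]tris(prop-2-yn-1-ol), mixture of diastereomers | C#CC(O)c1c(OC)c(C(O)C#C)c(OCc2ccccc2)c(C(O)C#C)c1CCc1cccc(OCc2ccccc2)c1 | intermediate
14 | 1,1',1''-[2-(benzyloxy)-4-methoxy-6-{2-[3-(benzyloxy)phenyl]ethyl}benzene-1,3,5-triyl]tris(prop-2-yn-1-one) | C#CC(=O)c1c(OC)c(C(=O)C#C)c(OCc2ccccc2)c(C(=O)C#C)c1CCc1cccc(OCc2ccccc2)c1 | intermediate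
15 | trans-1-methoxy-3-(trimethylsilyloxy)buta-1,3-diene | CO/C=C/C(=C)O[Si](C)(C)C | starting material
16 | threefold cycloadduct, each acyl group being a 6-methoxy-4-(trimethylsilyloxy)cyclohexa-1,4-diene-1-carbonyl unit (not isolated, mixture of diastereomers) | COC1C=C(O[Si](C)(C)C)CC=C1C(=O)c1c(OC)c(C(=O)C2=CCC(O[Si](C)(C)C)=CC2OC)c(OCc2ccccc2)c(C(=O)C2=CCC(O[Si](C)(C)C)=CC2OC)c1CCc1cccc(OCc2ccccc2)c1 | intermediate
17 | [2-(benzyloxy)-4-methoxy-6-{2-[3-(benzyloxy)phenyl]ethyl}benzene-1,3,5-triyl]tris[(4-hydroxyphenyl)methanone] | COc1c(C(=O)c2ccc(O)cc2)c(OCc2ccccc2)c(C(=O)c2ccc(O)cc2)c(CCc2cccc(OCc3ccccc3)c2)c1C(=O)c1ccc(O)cc1 | intermediate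
18 | 4,4',4''-{[2-(benzyloxy)-4-methoxy-6-{2-[3-(benzyloxy)phenyl]ethyl}benzene-1,3,5-triyl]tris(methylene)}triphenol | COc1c(Cc2ccc(O)cc2)c(OCc2ccccc2)c(Cc2ccc(O)cc2)c(CCc2cccc(OCc3ccccc3)c2)c1Cc1ccc(O)cc1 | intermediate
19 | 3-[2-(3-hydroxyphenyl)ethyl]-2,4,6-tris(4-hydroxybenzyl)-5-methoxyphenol | COc1c(Cc2ccc(O)cc2)c(O)c(Cc2ccc(O)cc2)c(CCc2cccc(O)c2)c1Cc1ccc(O)cc1 | target

**Step count**
Total: 13 steps. Longest linear sequence: 12 steps (steps 1–4 and 6–13, from diethyl malonate); step 5 is a one-step side branch.

**Steps most likely to fail**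

Step 6. After oxidative addition into the triflate, which sits between two ester groups on a fully substituted ring, transmetalation and reductive elimination may be slow. β-Hydride elimination (returning styrene 7 and the hydrodetriflated arene) or base-induced S–O cleavage of the triflate back to phenol 4 could then take over. The fallback sets out from triflate 5 and styrene 7 and replaces the sp3 partner by an sp2 one. A Mizoroki–Heck reaction (Pd(OAc)2, P(o-tolyl)3, Et3N, DMF, 90 °C) should give the stilbene triethyl 2-(benzyloxy)-4-methoxy-6-{(E)-2-[3-(benzyloxy)phenyl]ethenyl}benzene-1,3,5-tricarboxylate F1. Its C=C bond is then saturated with diimide generated from p-toluenesulfonylhydrazide and NaOAc in refluxing aqueous DME, which leaves the benzyl ethers and esters alone. This comes back to the route at compound 9.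

Step 12. Hydride delivery to three carbonyl groups, each twisted between two ortho substituents, may stop short of full deoxygenation. The strong acid may also protonate the electron-rich central ring and expel a 4-hydroxybenzyl group, or strip a benzyl ether early. The fallback sets out from 17 and avoids strong acid. NaBH4 in THF–MeOH should reduce the ketones to the tris-carbinol [2-(benzyloxy)-4-methoxy-6-{2-[3-(benzyloxy)phenyl]ethyl}benzene-1,3,5-triyl]tris[(4-hydroxyphenyl)methanol] F2. A single hydrogenolysis (H2, Pd/C, EtOH–AcOH) then cleaves the three doubly benzylic C–OH bonds together with the two benzyl ethers. This comes back to the route at the target 19 and replaces steps 12 and 13.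

Step 11. The threefold cycloaddition may stall after one or two rings, or the tris-ynone may be consumed by conjugate addition and oligomerization (including open-chain Mukaiyama–Michael addition of the silyl enol ether) before all three rings have closed. The fallback sets out from trialdehyde 11 and brings in the outer rings ready-made. Addition of 4-(benzyloxy)phenylmagnesium bromide in THF should give the tris-carbinol [2-(benzyloxy)-4-methoxy-6-{2-[3-(benzyloxy)phenyl]ethyl}benzene-1,3,5-triyl]tris{[4-(benzyloxy)phenyl]methanol} F3. Ionic reduction of the carbinols (Et3SiH, CF3CO2H, CH2Cl2, 0 °C) gives 2-(benzyloxy)-1,3,5-tris[4-(benzyloxy)benzyl]-4-methoxy-6-{2-[3-(benzyloxy)phenyl]ethyl}benzene F4. Hydrogenolysis of all five benzyl ethers (H2, Pd/C) comes back to the route at the target 19.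

**Further compounds**
F1 | step 6 | triethyl 2-(benzyloxy)-4-methoxy-6-{(E)-2-[3-(benzyloxy)phenyl]ethenyl}benzene-1,3,5-tricarboxylate | CCOC(=O)c1c(OC)c(C(=O)OCC)c(OCc2ccccc2)c(C(=O)OCC)c1/C=C/c1cccc(OCc2ccccc2)c1
F2 | step 12 | [2-(benzyloxy)-4-methoxy-6-{2-[3-(benzyloxy)phenyl]ethyl}benzene-1,3,5-triyl]tris[(4-hydroxyphenyl)methanol], mixture of diastereomers | COc1c(C(O)c2ccc(O)cc2)c(OCc2ccccc2)c(C(O)c2ccc(O)cc2)c(CCc2cccc(OCc3ccccc3)c2)c1C(O)c1ccc(O)cc1
F3 | step 11 | [2-(benzyloxy)-4-methoxy-6-{2-[3-(benzyloxy)phenyl]ethyl}benzene-1,3,5-triyl]tris{[4-(benzyloxy)phenyl]methanol}, mixture of diastereomers | COc1c(C(O)c2ccc(OCc3ccccc3)cc2)c(OCc2ccccc2)c(C(O)c2ccc(OCc3ccccc3)cc2)c(CCc2cccc(OCc3ccccc3)c2)c1C(O)c1ccc(OCc2ccccc2)cc1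
F4 | step 11 | 2-(benzyloxy)-1,3,5-tris[4-(benzyloxy)benzyl]-4-methoxy-6-{2-[3-(benzyloxy)phenyl]ethyl}benzene | COc1c(Cc2ccc(OCc3ccccc3)cc2)c(OCc2ccccc2)c(Cc2ccc(OCc3ccccc3)cc2)c(CCc2cccc(OCc3ccccc3)c2)c1Cc1ccc(OCc2ccccc2)cc1
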